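**Assumption:** the target has no stereocentre and no stereogenic double bond, so it is achiral and "single enantiomer" needs no stereocontrol.

## Retrosynthetic overview

- The target is opened at the phenol O–H: the last step is hydrogenolysis of a benzyl ether.
- The key disconnection is the aryl C(sp2)–CH2 bond: a 4-(benzyloxy)phenyl radical (from the aryl iodide) adds anti-Markovnikov to vinyl docosanoate, which already carries the complete ester (proposed new step).
- Vinyl docosanoate comes from docosanoic acid and vinyl acetate by transvinylation.
- No ring is formed; the benzene ring is bought.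

## Route

**Step 1**
Reactants: 1 docosanoic acid; 2 vinyl acetate (ethenyl acetate)
Product: 3 ethenyl docosanoate (vinyl docosanoate)
Conditions: Pd(OAc)2 (5 mol %), KOH (10 mol %), vinyl acetate (20 equiv)/THF, 45 °C, 24 h
Reagents that add atoms: none
Why: Pd(II)-catalysed transvinylation (vinyl interchange) of a carboxylic acid with vinyl acetate is an equilibrium that the large excess of vinyl acetate drives to the fatty vinyl ester.

**Step 2**
Reactants: 3 ethenyl docosanoate (2.0 equiv); 4 1-(benzyloxy)-4-iodobenzene (1.0 equiv)
Product: 5 2-[4-(benzyloxy)phenyl]ethyl docosanoate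
Conditions: 10-phenylphenothiazine (PTH, 5 mol %), cyclohexanethiol (20 mol %), HCO2Na (3 equiv), DMSO/t-BuOH/H2O (10:10:1), 390 nm LED, 40 °C, 16 h
Reagents that add atoms: none
Why: Proposed new method: anti-Markovnikov radical hydroarylation of an O-vinyl fatty ester, in which photoexcited PTH (E* about −2.1 V vs SCE) or the CO2 radical anion chain carrier reduces the aryl iodide, loss of iodide gives the short-lived 4-(benzyloxy)phenyl radical, this adds to the unsubstituted CH2 terminus of 3 (k about 10^8 M−1 s−1, faster than H-abstraction because the thiol is catalytic and the solvents are poor H-donors), the nucleophilic α-acyloxyalkyl radical is quenched by polarity-matched hydrogen-atom transfer from the thiol before it can add to a second vinyl ester, and the thiyl radical regenerates the CO2 radical anion from formate, so the ester C–O bond is carried through untouched; the closest known reaction type is the photoredox/thiol reductive hydroarylation of vinyl carbamates and enamides with aryl halides (and Meerwein-type aryl radical additions to enol esters), which has not been shown for vinyl esters of fatty acids as a route to 2-arylethyl esters.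

**Step 3**
Reactants: 5 2-[4-(benzyloxy)phenyl]ethyl docosanoate (chromatographed free of thiol)
Product: 6 2-(4-hydroxyphenyl)ethyl docosanoate
Conditions: H2 (1 atm), 10 % Pd/C, EtOAc/THF (1:1), rt
Reagents that add atoms: none
Why: Catalytic hydrogenolysis of an aryl benzyl ether is reliable, and the saturated alkyl ester and the arene are inert at 1 atm and room temperature.

## Compound list

1 | docosanoic acid (behenic acid) | CCCCCCCCCCCCCCCCCCCCCC(=O)O | starting material
2 | vinyl acetate (ethenyl acetate) | C=COC(C)=O | starting material
3 | ethenyl docosanoate (vinyl docosanoate) | CCCCCCCCCCCCCCCCCCCCCC(=O)OC=C | intermediate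
4 | 1-(benzyloxy)-4-iodobenzene | Ic1ccc(OCc2ccccc2)cc1 | starting material
5 | 2-[4-(benzyloxy)phenyl]ethyl docosanoate | CCCCCCCCCCCCCCCCCCCCCC(=O)OCCc1ccc(OCc2ccccc2)cc1 | intermediate
6 | 2-(4-hydroxyphenyl)ethyl docosanoate | CCCCCCCCCCCCCCCCCCCCCC(=O)OCCc1ccc(O)cc1 | target

## Summary

Total step count: 3. Longest linear sequence: 3 steps (1 → 3 → 5 → 6).

**Steps most likely to fail**

1. **Step 2 (proposed new hydroarylation).** The risks are hydrodeiodination of 4, thiol–ene loss of the catalyst, telomerisation of 3, and poor solubility of the C22 ester. The fallback uses known chemistry, sets out from 4 (with acid 1) and comes back at 5. Iodine–magnesium exchange on 4 (i-PrMgCl·LiCl, THF, 0 °C) gives [4-(benzyloxy)phenyl]magnesium chloride F3. F3 opens ethylene oxide (CuI 10 mol %, −30 to 0 °C, 1 M HCl work-up) to give 2-[4-(benzyloxy)phenyl]ethanol F4. Carbodiimide esterification of F4 with 1 (EDC·HCl, DMAP, CH2Cl2, rt) gives 5.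

2. **Step 1 (transvinylation).** The risks are incomplete equilibrium and Pd black formation with the poorly soluble C22 acid. The fallback sets out from 1 and comes back at 3. Acid 1 is converted with SOCl2 (cat. DMF, toluene, 70 °C) into docosanoyl chloride F1. Lithium ethenolate F2 is made separately by cycloreversion of 2-lithiotetrahydrofuran (n-BuLi in THF, rt, 16 h). F2 is O-acylated with F1 (−78 to 0 °C) to give 3.

3. **Step 3 (debenzylation).** The risks are catalyst poisoning by sulfur traces and low solubility of the waxy ester. The fallback changes the protecting group, sets out from 3 and comes back at 6. 4-Iodophenol F5 (purchased) is silylated (TIPSCl, imidazole, DMF, rt) to give (4-iodophenoxy)tri(propan-2-yl)silane F6. F6 is coupled with 3 under the step 2 conditions to give 2-(4-{[tri(propan-2-yl)silyl]oxy}phenyl)ethyl docosanoate F7. Fluoride cleavage (TBAF/AcOH 1:1, THF, 0 °C) gives 6 without hydrogenation.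

## Further compounds

F1 | step 1 | docosanoyl chloride | CCCCCCCCCCCCCCCCCCCCCC(=O)Cl
F2 | step 1 | lithium ethenolate | [Li+].[O-]C=C
F3 | step 2 | [4-(benzyloxy)phenyl]magnesium chloride | Cl[Mg]c1ccc(OCc2ccccc2)cc1
F4 | step 2 | 2-[4-(benzyloxy)phenyl]ethanol | OCCc1ccc(OCc2ccccc2)cc1
F5 | step 3 | 4-iodophenol (purchased) | Oc1ccc(I)cc1
F6 | step 3 | (4-iodophenoxy)tri(propan-2-yl)silane | CC(C)[Si](Oc1ccc(I)cc1)(C(C)C)C(C)C
F7 | step 3 | 2-(4-{[tri(propan-2-yl)silyl]oxy}phenyl)ethyl docosanoate | CCCCCCCCCCCCCCCCCCCCCC(=O)OCCc1ccc(O[Si](C(C)C)(C(C)C)C(C)C)cc1
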